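## Retrosynthetic overview

1. The target comes from acetylation of the C10 alcohol, after hydroxyl-directed epoxidation of C8=C9; the 10α-allylic alcohol comes from ketoreductase reduction of a C10 enone that already carries the C6 isovalerate.
2. The seven-membered ring (last carbocycle) is closed by ring-closing metathesis at C8=C9, between a 1-hydroxyallyl arm on C1 and a 1-hydroxy-3-methylbut-3-enyl arm on C5 of a trans-disubstituted cyclopentane.
3. The arms come from chelation-controlled methallylation of a C6 aldehyde and vinyl addition to a C10 aldehyde (kept as an acetal until then).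
4. The five-membered ring comes from an amine-catalysed intramolecular aldol of a keto aldehyde (C5 onto the C4 isopropyl ketone), itself made by ozonolysis of a cyclohexene.
5. That cyclohexene (a sacrificial six-membered ring, made first) comes from a catalytic enantioselective Diels–Alder reaction of methacrolein with 2-isopropylbutadiene, which sets quaternary C1. Ring order: six (opened), five, seven, oxirane.

Locants used throughout (daucane skeleton): C1 = angular carbon bearing CH3; C2, C3 = the CH2 groups of the five-membered ring; C4 = carbon bearing OH and isopropyl; C5 = ring-fusion CH; C6 (O-acyl), C7 (CH2), C8 (C–CH3), C9, C10 (O) complete the seven-membered ring back to C1. The target is 1S,4R,5S,6S,8R,9S,10S.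

Assumption: the (S)-oxazaborolidinium catalyst gives the (1S) Diels–Alder aldehyde, as reported for isoprene; if the facial sense were the opposite, the (R)-catalyst is used.

## Route

Step 1
Reactants: 1 3-methylbut-1-yne; 2 ethene
Product: 3 2-(propan-2-yl)buta-1,3-diene
Conditions: second-generation Grubbs catalyst (H2IMes)(PCy3)Cl2Ru=CHPh (2 mol%), ethene (3 bar), CH2Cl2, 40 °C; flash distillation
Reagents that add atoms: none
Why: Ene–yne cross-metathesis: the ruthenium methylidene adds across the terminal alkyne and ethene releases the vinylcarbene as the 2-substituted 1,3-diene; no stereocenter is formed.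

Step 2
Reactants: 3 2-(propan-2-yl)buta-1,3-diene; 4 methacrolein
Product: 5 (1S)-1-methyl-4-(propan-2-yl)cyclohex-3-ene-1-carbaldehyde
Conditions: (3aS)-1-(2-methylphenyl)-3,3-diphenyltetrahydro-3H-pyrrolo[1,2-c][1,3,2]oxazaborole activated with HN(SO2CF3)2 (10 mol%), CH2Cl2, −78 to −40 °C
Reagents that add atoms: none
Why: Catalytic enantioselective Diels–Alder reaction: the chiral oxazaborolidinium cation binds the formyl group and shields one face of methacrolein, so quaternary C1 is set as S, and the 2-alkyl diene gives the 1,4 ("para") regioisomer.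

Step 3
Reactants: 5 (1S)-1-methyl-4-(propan-2-yl)cyclohex-3-ene-1-carbaldehyde
Product: 6 (4S)-4-(dimethoxymethyl)-4-methyl-1-(propan-2-yl)cyclohex-1-ene
Conditions: HC(OMe)3, MeOH, p-toluenesulfonic acid (cat.), rt
Reagents that add atoms: trimethyl orthoformate, COC(OC)OC
Why: Acid-catalysed acetalisation masks the non-enolisable C10 aldehyde and makes this group the bulkiest substituent on C1; no stereocenter is touched.

Step 4
Reactants: 6 (4S)-4-(dimethoxymethyl)-4-methyl-1-(propan-2-yl)cyclohex-1-ene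
Product: 8 (3S)-3-(dimethoxymethyl)-3,7-dimethyl-6-oxooctanal, via secondary ozonide 7 (not isolated)
Conditions: O3, CH2Cl2, −78 °C; then Me2S, −78 °C to rt
Reagents that add atoms: ozone, [O-][O+]=O
Why: Ozonolysis with reductive work-up cleaves the only C=C bond into the C4 isopropyl ketone and the C6 aldehyde; the acetal and the quaternary centre are inert.

Step 5
Reactants: 8 (3S)-3-(dimethoxymethyl)-3,7-dimethyl-6-oxooctanal
Product: 9 (1R,2R,5S)-5-(dimethoxymethyl)-2-hydroxy-5-methyl-2-(propan-2-yl)cyclopentane-1-carbaldehyde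
Conditions: proline (30 mol%, matched enantiomer as required for 9), DMSO, rt, 24 h
Reagents that add atoms: none
Why: Enamine-catalysed intramolecular aldol (5-enolexo; only the aldehyde forms the enamine, the ketone is the acceptor); the reaction is reversible and the most stable isomer has the formyl group trans to both bulky neighbours (acetal on C1, isopropyl on C4) and cis to the hydrogen-bonded hydroxyl, which fixes C4 (OH cis to the C1 methyl) and C5.

Step 6
Reactants: 9 (1R,2R,5S)-5-(dimethoxymethyl)-2-hydroxy-5-methyl-2-(propan-2-yl)cyclopentane-1-carbaldehyde; 10 (2-methylprop-2-en-1-yl)magnesium chloride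
Product: 11 (1R,2S,3S)-3-(dimethoxymethyl)-2-[(1S)-1-hydroxy-3-methylbut-3-en-1-yl]-3-methyl-1-(propan-2-yl)cyclopentan-1-ol
Conditions: 10 (2.5 equiv), THF, −78 °C; aq. NH4Cl
Reagents that add atoms: none
Why: Cram-chelate-controlled Grignard addition: the magnesium alkoxide of the C4 hydroxyl chelates the aldehyde oxygen and the allylic nucleophile enters from the side of the C5 hydrogen, away from quaternary C1, giving the 6S carbinol.

Step 7
Reactants: 11 (1R,2S,3S)-3-(dimethoxymethyl)-2-[(1S)-1-hydroxy-3-methylbut-3-en-1-yl]-3-methyl-1-(propan-2-yl)cyclopentan-1-ol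
Product: 12 (1S,2S,3R)-3-hydroxy-2-[(1S)-1-hydroxy-3-methylbut-3-en-1-yl]-1-methyl-3-(propan-2-yl)cyclopentane-1-carbaldehyde
Conditions: pyridinium p-toluenesulfonate (cat.), acetone/H2O 9:1, 50 °C
Reagents that add atoms: water, O
Why: Mild acid hydrolysis of the dimethyl acetal; the formyl group is trans to both hydroxyl-bearing neighbours, so lactol formation is disfavoured, and the tertiary alcohol and 1,1-disubstituted alkene survive.

Step 8
Reactants: 12 (1S,2S,3R)-3-hydroxy-2-[(1S)-1-hydroxy-3-methylbut-3-en-1-yl]-1-methyl-3-(propan-2-yl)cyclopentane-1-carbaldehyde; 13 ethenylmagnesium bromide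
Product: 14 (1R,2S,3S)-3-[(1RS)-1-hydroxyprop-2-en-1-yl]-2-[(1S)-1-hydroxy-3-methylbut-3-en-1-yl]-3-methyl-1-(propan-2-yl)cyclopentan-1-ol (both C10 epimers)
Conditions: 13 (4 equiv), THF, −78 to 0 °C; aq. NH4Cl
Reagents that add atoms: none
Why: Grignard 1,2-addition to the neopentyl aldehyde (two equivalents are consumed by the hydroxyls); C10 forms without control and both epimers are carried on, because the centre is erased in step 10 and reset in step 12.

Step 9
Reactants: 14 (1R,2S,3S)-3-[(1RS)-1-hydroxyprop-2-en-1-yl]-2-[(1S)-1-hydroxy-3-methylbut-3-en-1-yl]-3-methyl-1-(propan-2-yl)cyclopentan-1-ol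
Product: 15 (1S,4R,5S,6S,10RS)-dauc-8-ene-4,6,10-triol (both C10 epimers)
Conditions: second-generation Grubbs catalyst (H2IMes)(PCy3)Cl2Ru=CHPh (5 mol%), CH2Cl2 (5 mM), 40 °C
Reagents that add atoms: none
Why: Ring-closing metathesis between the monosubstituted and the 1,1-disubstituted alkene closes the trans-fused seven-membered ring with the trisubstituted C8=C9 bond, driven by loss of ethene.

Step 10
Reactants: 15 (1S,4R,5S,6S,10RS)-dauc-8-ene-4,6,10-triol
Product: 16 (1S,4R,5S,6S)-4,6-dihydroxydauc-8-en-10-one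
Conditions: activated MnO2 (20 equiv), CH2Cl2, rt
Reagents that add atoms: none
Why: Chemoselective allylic oxidation: MnO2 oxidises only the allylic C10 alcohol (not the saturated C6 or tertiary C4 hydroxyl), so both epimers converge on one enone.

Step 11
Reactants: 16 (1S,4R,5S,6S)-4,6-dihydroxydauc-8-en-10-one; 17 3-methylbutanoic anhydride
Product: 18 (1S,4R,5S,6S)-4-hydroxy-10-oxodauc-8-en-6-yl 3-methylbutanoate
Conditions: 17 (1.5 equiv), pyridine, 4-(dimethylamino)pyridine (cat.), CH2Cl2, 0 °C to rt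
Reagents that add atoms: none
Why: Nucleophile-catalysed acyl transfer (DMAP acylation) esterifies the only secondary hydroxyl; the hindered tertiary C4 hydroxyl does not react, and the mild base avoids vinylogous elimination of the new ester.

Step 12
Reactants: 18 (1S,4R,5S,6S)-4-hydroxy-10-oxodauc-8-en-6-yl 3-methylbutanoate
Product: 19 (1S,4R,5S,6S,10R)-4,10-dihydroxydauc-8-en-6-yl 3-methylbutanoate
Conditions: ketoreductase (NADPH-dependent, variant selected from a panel for 10R), NADP+ (cat.), propan-2-ol (10 vol%), KH2PO4/K2HPO4 buffer pH 7, DMSO (10 vol%), 30 °C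
Reagents that add atoms: none
Why: Enzymatic carbonyl reduction by a ketoreductase: hydride from NADPH (recycled with propan-2-ol) is delivered to the β face of the enone carbonyl under enzyme control, giving the 10α (10R) allylic alcohol regardless of the substrate's own bias; only C=O is reduced.

Step 13
Reactants: 19 (1S,4R,5S,6S,10R)-4,10-dihydroxydauc-8-en-6-yl 3-methylbutanoate
Product: 20 (1S,4R,5S,6S,8R,9S,10S)-8,9-epoxy-4,10-dihydroxydaucan-6-yl 3-methylbutanoate
Conditions: VO(acac)2 (5 mol%), t-BuOOH (1.5 equiv, decane), CH2Cl2, 0 °C to rt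
Reagents that add atoms: tert-butyl hydroperoxide, CC(C)(C)OO
Why: Hydroxyl-directed vanadium-catalysed epoxidation (Sharpless–Michaelson type): the vanadate ester of the C10 alcohol delivers oxygen syn, which for cyclohept-2-enols gives the cis epoxy alcohol, here the 8α,9α-epoxide (8R,9S).

Step 14
Reactants: 20 (1S,4R,5S,6S,8R,9S,10S)-8,9-epoxy-4,10-dihydroxydaucan-6-yl 3-methylbutanoate
Product: 21 (1S,4R,5S,6S,8R,9S,10S)-10-acetoxy-8,9-epoxy-4-hydroxydaucan-6-yl 3-methylbutanoate
Conditions: Ac2O (1.5 equiv), pyridine, 4-(dimethylamino)pyridine (cat.), CH2Cl2, 0 °C to rt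
Reagents that add atoms: acetic anhydride, CC(=O)OC(C)=O
Why: DMAP-catalysed acetylation of the secondary C10 hydroxyl; the tertiary C4 hydroxyl, the epoxide and the isovalerate are untouched under these mild conditions.

## Compound list

1 | 3-methylbut-1-yne | CC(C)C#C | starting material
2 | ethene | C=C | starting material
3 | 2-(propan-2-yl)buta-1,3-diene | C=CC(=C)C(C)C | intermediate
4 | methacrolein (2-methylprop-2-enal) | CC(=C)C=O | starting material
5 | (1S)-1-methyl-4-(propan-2-yl)cyclohex-3-ene-1-carbaldehyde | O=C[C@@]1(C)CCC(C(C)C)=CC1 | intermediate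
6 | (4S)-4-(dimethoxymethyl)-4-methyl-1-(propan-2-yl)cyclohex-1-ene | COC(OC)[C@@]1(C)CCC(C(C)C)=CC1 | intermediate
7 | secondary ozonide, (4S)-4-(dimethoxymethyl)-4-methyl-1-(propan-2-yl)-7,8,9-trioxabicyclo[4.2.1]nonane (both bridgehead configurations) | CC(C)C12CC[C@](C)(C(OC)OC)CC(O1)OO2 | intermediate (not isolated)
8 | (3S)-3-(dimethoxymethyl)-3,7-dimethyl-6-oxooctanal | O=CC[C@@](C)(C(OC)OC)CCC(=O)C(C)C | intermediate
9 | (1R,2R,5S)-5-(dimethoxymethyl)-2-hydroxy-5-methyl-2-(propan-2-yl)cyclopentane-1-carbaldehyde | COC(OC)[C@@]1(C)CC[C@@](O)(C(C)C)[C@@H]1C=O | intermediate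
10 | (2-methylprop-2-en-1-yl)magnesium chloride (methallylmagnesium chloride) | CC(=C)C[Mg]Cl | starting material
11 | (1R,2S,3S)-3-(dimethoxymethyl)-2-[(1S)-1-hydroxy-3-methylbut-3-en-1-yl]-3-methyl-1-(propan-2-yl)cyclopentan-1-ol | COC(OC)[C@@]1(C)CC[C@@](O)(C(C)C)[C@@H]1[C@@H](O)CC(C)=C | intermediate
12 | (1S,2S,3R)-3-hydroxy-2-[(1S)-1-hydroxy-3-methylbut-3-en-1-yl]-1-methyl-3-(propan-2-yl)cyclopentane-1-carbaldehyde | O=C[C@@]1(C)CC[C@@](O)(C(C)C)[C@@H]1[C@@H](O)CC(C)=C | intermediate
13 | ethenylmagnesium bromide (vinylmagnesium bromide) | C=C[Mg]Br | starting material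
14 | (1R,2S,3S)-3-[(1RS)-1-hydroxyprop-2-en-1-yl]-2-[(1S)-1-hydroxy-3-methylbut-3-en-1-yl]-3-methyl-1-(propan-2-yl)cyclopentan-1-ol (C10 epimers) | C=CC(O)[C@@]1(C)CC[C@@](O)(C(C)C)[C@@H]1[C@@H](O)CC(C)=C | intermediate
15 | (1S,4R,5S,6S,10RS)-dauc-8-ene-4,6,10-triol (C10 epimers) | OC1C=C(C)C[C@H](O)[C@@H]2[C@]1(C)CC[C@@]2(O)C(C)C | intermediate
16 | (1S,4R,5S,6S)-4,6-dihydroxydauc-8-en-10-one | O=C1C=C(C)C[C@H](O)[C@@H]2[C@]1(C)CC[C@@]2(O)C(C)C | intermediate
17 | 3-methylbutanoic anhydride (isovaleric anhydride) | CC(C)CC(=O)OC(=O)CC(C)C | starting material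
18 | (1S,4R,5S,6S)-4-hydroxy-10-oxodauc-8-en-6-yl 3-methylbutanoate | O=C1C=C(C)C[C@H](OC(=O)CC(C)C)[C@@H]2[C@]1(C)CC[C@@]2(O)C(C)C | intermediate
19 | (1S,4R,5S,6S,10R)-4,10-dihydroxydauc-8-en-6-yl 3-methylbutanoate | O[C@@H]1C=C(C)C[C@H](OC(=O)CC(C)C)[C@@H]2[C@]1(C)CC[C@@]2(O)C(C)C | intermediate
20 | (1S,4R,5S,6S,8R,9S,10S)-8,9-epoxy-4,10-dihydroxydaucan-6-yl 3-methylbutanoate | O[C@@H]1[C@@H]2O[C@]2(C)C[C@H](OC(=O)CC(C)C)[C@@H]2[C@]1(C)CC[C@@]2(O)C(C)C | intermediate
21 | (1S,4R,5S,6S,8R,9S,10S)-10-acetoxy-8,9-epoxy-4-hydroxydaucan-6-yl 3-methylbutanoate | CC(=O)O[C@@H]1[C@@H]2O[C@]2(C)C[C@H](OC(=O)CC(C)C)[C@@H]2[C@]1(C)CC[C@@]2(O)C(C)C | target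

## Step count and risks

Total steps: 14. Longest linear sequence: 14 (the route is linear from 3-methylbut-1-yne).

The three steps most likely to fail:

Step 5 (intramolecular aldol). The tertiary aldol may dehydrate to the enal, the ketone-enolate mode may compete, or the wrong C4 face may be taken. The fallback sets out from 8 and comes back at 9. The aldehyde of 8 is oxidised (NaClO2, NaH2PO4, 2-methylbut-2-ene, t-BuOH/H2O) to (3S)-3-(dimethoxymethyl)-3,7-dimethyl-6-oxooctanoic acid F1. F1 is converted (EtSH, dicyclohexylcarbodiimide, DMAP) into S-ethyl (3S)-3-(dimethoxymethyl)-3,7-dimethyl-6-oxooctanethioate F2. F2 is cyclised by soft enolisation (MgBr2·OEt2, i-Pr2NEt, CH2Cl2), in which only the thioester is enolised and the magnesium-chelated aldolate places the hydroxyl cis to the acyl group, to S-ethyl (1R,2R,5S)-5-(dimethoxymethyl)-2-hydroxy-5-methyl-2-(propan-2-yl)cyclopentane-1-carbothioate F3. Fukuyama reduction of F3 (Et3SiH, palladium on carbon, acetone) returns aldehyde 9.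

Step 6 (chelation-controlled methallylation). Retro-aldol of the magnesium aldolate or incomplete chelation could erode the C6 selectivity. The fallback sets out from 9 and comes back at 11 with reagent control in place of substrate control: 9 is treated with B-methallyldiisopinocampheylborane, (Ipc)2B–CH2C(CH3)=CH2, of the series derived from (+)-α-pinene (made from the B-methoxy borane and 10), in Et2O at −78 °C, followed by NaOH/H2O2 work-up. The chair-like allylboration transition state fixes 6S and gives 11 directly; no new isolated compound is involved.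

Step 12 (ketoreductase reduction of the hindered bicyclic enone). No panel enzyme may accept the substrate or give the 10R alcohol. The fallback sets out from 12 and comes back at 19, making C10 by reagent-controlled C–C bond formation instead of ketone reduction. Compound 12 is acylated first (17, pyridine, DMAP) to (1S)-1-[(1S,2S,5R)-2-formyl-5-hydroxy-2-methyl-5-(propan-2-yl)cyclopentyl]-3-methylbut-3-en-1-yl 3-methylbutanoate F4. A catalyst-controlled Nozaki–Hiyama–Kishi vinylation of F4 (vinyl bromide, CrCl2, NiCl2 (cat.), chiral oxazoline–sulfonamide ligand, Et3N, THF; ester-tolerant) gives (1S)-1-[(1S,2S,5R)-5-hydroxy-2-[(1R)-1-hydroxyprop-2-en-1-yl]-2-methyl-5-(propan-2-yl)cyclopentyl]-3-methylbut-3-en-1-yl 3-methylbutanoate F5. Ring-closing metathesis of F5 (second-generation Grubbs catalyst (H2IMes)(PCy3)Cl2Ru=CHPh, CH2Cl2, 40 °C) delivers 19.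

## Further compounds

F1 | step 5 | (3S)-3-(dimethoxymethyl)-3,7-dimethyl-6-oxooctanoic acid | OC(=O)C[C@@](C)(C(OC)OC)CCC(=O)C(C)C
F2 | step 5 | S-ethyl (3S)-3-(dimethoxymethyl)-3,7-dimethyl-6-oxooctanethioate | CCSC(=O)C[C@@](C)(C(OC)OC)CCC(=O)C(C)C
F3 | step 5 | S-ethyl (1R,2R,5S)-5-(dimethoxymethyl)-2-hydroxy-5-methyl-2-(propan-2-yl)cyclopentane-1-carbothioate | COC(OC)[C@@]1(C)CC[C@@](O)(C(C)C)[C@@H]1C(=O)SCC
F0 | step 6 | none | none
F4 | step 12 | (1S)-1-[(1S,2S,5R)-2-formyl-5-hydroxy-2-methyl-5-(propan-2-yl)cyclopentyl]-3-methylbut-3-en-1-yl 3-methylbutanoate | O=C[C@@]1(C)CC[C@@](O)(C(C)C)[C@@H]1[C@@H](OC(=O)CC(C)C)CC(C)=C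
F5 | step 12 | (1S)-1-[(1S,2S,5R)-5-hydroxy-2-[(1R)-1-hydroxyprop-2-en-1-yl]-2-methyl-5-(propan-2-yl)cyclopentyl]-3-methylbut-3-en-1-yl 3-methylbutanoate | C=C[C@@H](O)[C@@]1(C)CC[C@@](O)(C(C)C)[C@@H]1[C@@H](OC(=O)CC(C)C)CC(C)=C
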